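# Proposed total synthesis of mollicellin B by a tethered pyranone–alkyne Diels–Alder reaction

## The problem

Mollicellin B (23) is an achiral depsidone. Ring A and ring B are joined twice, by a diaryl ether oxygen and by an aryl ester, and these two links make the seven-membered lactone ring C. Ring B is also fused to a 2,2-dimethylchroman-4-one (ring D). With no stereocentre, the whole difficulty is regiochemical. Ring A carries six different substituents in fixed order (lactone carbonyl, methyl, H, hydroxyl, formyl, ether oxygen). Ring B carries three oxygens, a methyl group and the ring D acyl carbon around a single C–H.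

The two oxygens that ring B gives to ring C sit on adjacent carbons and must be told apart. The one next to the ring B methyl becomes the ester oxygen; the one para to the chromanone carbonyl carbon becomes the ether oxygen. The lactone is an activated aryl ester and opens with bases and nucleophiles. The salicylaldehyde does not tolerate oxidants, hydrogenation or strong heating with nucleophiles. The chromanone can open by retro-oxa-Michael reaction under strong base or hard Lewis acid.

The feature that makes the key step possible lies in ring A. The carbon bearing the lactone carbonyl and the carbon bearing the methyl group are neighbours, which is the C2–C3 unit of but-2-ynoic acid (16). The other four ring A carbons, with ether oxygen and hydroxyl in a 1,3-relation, map onto C6, C5, C4 and C3 of a 6-aryloxy-4-alkoxy-2-pyranone. The catechol unit of ring B is the tether that holds the two halves together.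

## Retrosynthesis

**Formyl group (23 ⇒ 21).** The C–CHO bond is cut first. The formyl carbon lies between the free hydroxyl and the ether oxygen, ortho to a phenol that can direct an electrophile. An aldehyde would not survive hydrogenolysis or the thermolysis of the key step. The pyranone carbon that becomes this position (C5) is not the nucleophilic site of the pyranone, so the carbon cannot be brought in earlier with confidence. The forward reaction must be an ortho-formylation of phenol 21 that prefers this site over the ortho carbon next to the methyl group.

**Benzyl ether (21 ⇒ 20).** The ring A hydroxyl is masked as a benzyl ether. It comes from the 4-hydroxyl of the pyranone, which would be ionised and useless in the ether-forming step if left free. Benzyl is chosen because hydrogenolysis leaves the lactone and the chromanone alone.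

**Ring A and ring C together (20 ⇒ 18, through 19).** Two ring A bonds are cut: carboxyl-bearing carbon to ether-bearing carbon, and methyl-bearing carbon to the neighbouring CH. The classical cuts (ester or diaryl ether) would need a fully substituted orsellinic acid partner and two separate bond formations to close ring C on crowded arenes. This cut instead makes ring A from nothing and closes ring C in the same event. The precursor 18 holds only rings B and D with a butynoyl group and a pyranonyl group on the two catechol oxygens. The forward reaction must be an intramolecular cycloaddition through a seven-membered-ring tether, followed by decarboxylative cycloreversion, and it must outrun transfer of either acyl-type group.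

**Ester (18 ⇒ 15 + 16).** The ester C–O bond is cut last before the key step, so that the ynoate never meets the basic conditions of the ether formation. The forward reaction is a neutral esterification of a hindered phenol.

**Pyranonyl ether (15 ⇒ 14 + 5).** The C6–O bond of the pyranone is cut, which corresponds to addition–elimination of a phenoxide on chloropyranone 5. The two hydroxyls of catechol 14 differ in acidity because only the 7-hydroxyl is para to the chromanone carbonyl, and this difference has to carry the selectivity.

**Pyranone (5 ⇒ 4 ⇒ 2 ⇒ 1).** Benzyl ether 5 comes from 6-chloro-4-hydroxy-2-pyranone 4. Pyranone 4 is the hydrolysis and decarboxylation product of acid chloride 2, the known self-condensation product of malonyl dichloride (1).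

**Rings B and D (14 ⇒ 12 ⇒ 8 + 9; 8 ⇒ 7 ⇒ 6).** Catechol 14 is the demethylation product of 12. In 12 the aryl–acyl bond and the ring D ether bond are cut together, leading to hydroquinone 8 and 3,3-dimethylacrylic acid (9). The acylation site is ortho to the unhindered hydroxyl and para to the methoxy group; the hindered hydroxyl has no free ortho position. Hydroquinone 8 comes from commercial 2-methoxy-6-methylphenol (6) by para-oxidation to quinone 7 and reduction.

## Roads not taken

**Alternative 1:** The cut lies in ring B, between the carbon that will carry the chromanone oxygen and the neighbouring CH. In the forward direction a squaric-acid-derived 4-hydroxy-4-isopropenyl-3-aryloxycyclobutenone A1, whose aryloxy group is the finished ring A methyl ester, opens on heating to a dienylketene. This closes by 6π electrocyclisation and tautomerises to the diaryl ether hydroquinone A2.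
- *Merits:* the oxygen pattern of ring B is programmed exactly. The diaryl ether is made by addition–elimination on a cyclobutenone, not by coupling two crowded arenes. The two hydroxyls of A2 are differentiated for lactonisation and for chromanone annulation.
- *Weak points:* A1 needs a cyclobutenone with hydrogen at C2 and a separately made, fully substituted ring A phenol. The step forms one C–C bond and one ring. After it, a doubly ortho-substituted methyl benzoate must be lactonised, ring D annulated, and one of three aryl methyl groups oxidised to the aldehyde, for which no selectivity handle exists.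
- *Comparison:* in regiochemical certainty for ring B, and in avoiding a strained pericyclic transition state, this road is the better one. The chosen plan sets against it that ring B comes from phenol 6 in four conventional steps, that its key step closes two rings and ends two steps from 23, and that the formyl group is introduced directly.

**Alternative 2:** The cut lies in ring A, between the carboxyl-bearing and the methyl-bearing carbon. An aryl 3,5,7-trioxooctanoate A3, esterified to a fluorinated ring B chromanone, is folded by base and then acid in an aldol condensation to the depside A4. Ring C would then be closed by intramolecular displacement of the fluoride, which is para to the chromanone carbonyl.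
- *Merits:* the route follows the polyketide logic of the natural product. The hindered depside ester is obtained without esterifying an orsellinic acid. The ring C closure is a conventional substitution on an activated aryl fluoride, arguably more certain than a seven-membered-ring-forming cycloaddition.
- *Weak points:* in A3 the aryloxide is a good leaving group, so Claisen-type C-acylation and lactonisation to a pyranone both compete with the aldol and both destroy the ester. Building the polyketone chain on an aryl ester that also contains a ketone is itself difficult. The fluorinated ring B needs its own synthesis.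
- *Comparison:* after ring C closure this road meets the chosen route at phenol 21 and shares its formylation, so the endgame is equal. The chosen plan sets against the safer ring C closure that 18 is assembled from stable partners (5, 14, 16) and that ring A and ring C arise together.

**Alternative 3:** The cut is the ester C(=O)–O bond, seen as an oxygen insertion. A xanthone A5 is treated with a strong peracid; the ring B aryl carbon migrates to oxygen and the central pyranone expands to the depsidone core A6.
- *Merits:* A5 is a robust aromatic compound available by convergent acylation and cyclodehydration. One step gives ring C with both of its links. No high dilution or thermolysis is needed, a real advantage on scale.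
- *Weak points:* the xanthone carbonyl is a doubly vinylogous carbonate and reacts only with forcing peracids, to which two electron-rich arenes are then exposed. Two aryl groups compete for migration. A6 still lacks ring D and has a methyl group where the formyl group belongs, so demethylation, chromanone annulation on a sensitive depsidone, deacetylation and a selective methyl-to-formyl oxidation remain.
- *Comparison:* in convergence and operational simplicity of the key step this road is at least equal. The chosen plan sets against it that ring D is in place before the key step, that no oxidant touches the electron-rich rings, and that only two steps follow the key step.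

Key step: step 10

## Route

Remark: 23 has no stereocentre; the transient centres of 19 and 22 are formed as racemates and are written without configuration. Two molecules of 1 are consumed in step 1.

Step 1
Reactants: 1 malonyl dichloride (two molecules)
Product: 2 6-chloro-4-hydroxy-2-oxo-2H-pyran-3-carbonyl chloride
Conditions: neat, N2, 20 °C, 5–7 d, HCl vented; solid filtered and washed with dry Et2O
Reagents that add atoms: none
Why: Known self-condensation of malonyl dichloride: C-acylation of one molecule by a second, then O-acylative ring closure through the acid chloride enol, each with loss of HCl, gives the crystalline pyranone.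

Step 2
Reactants: 2 6-chloro-4-hydroxy-2-oxo-2H-pyran-3-carbonyl chloride
Product: 4 6-chloro-4-hydroxy-2H-pyran-2-one, via pyranone-3-carboxylic acid 3 (not isolated)
Conditions: H2O/1,4-dioxane, 20 → 60 °C until gas evolution ends
Reagents that add atoms: none
Why: Hydrolysis of the exocyclic acid chloride, then decarboxylation of the resulting vinylogous β-keto acid on warming. The ring chloride at C6 is a far weaker electrophile and should survive the acidic aqueous medium.

Step 3
Reactants: 4 6-chloro-4-hydroxy-2H-pyran-2-one
Product: 5 4-(benzyloxy)-6-chloro-2H-pyran-2-one
Conditions: BnOH, PPh3, DIAD (premixed), THF, 0 → 20 °C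
Reagents that add atoms: benzyl alcohol, OCc1ccccc1
Why: Mitsunobu O-alkylation: the acidic 4-hydroxyl of a 4-hydroxy-2-pyranone is a good pronucleophile and is alkylated on O4 under these neutral conditions, which also spare the C6–Cl bond.

Step 4
Reactants: 6 2-methoxy-6-methylphenol
Product: 7 2-methoxy-6-methyl-1,4-benzoquinone
Conditions: (KSO3)2NO (2.2 equiv), KH2PO4, H2O/acetone, 0 → 20 °C
Reagents that add atoms: potassium nitrosodisulfonate, [K+].[K+].[O]N(S(=O)(=O)[O-])S(=O)(=O)[O-]
Why: Teuber oxidation of a phenol with both ortho positions blocked and the para position free gives the para-quinone.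

Step 5
Reactants: 7 2-methoxy-6-methyl-1,4-benzoquinone
Product: 8 2-methoxy-6-methylbenzene-1,4-diol
Conditions: H2 (1 atm), Pd/C, EtOAc, 20 °C; filtered under Ar and used at once
Reagents that add atoms: none
Why: Catalytic hydrogenation of a quinone to the hydroquinone is fast and clean; the air-sensitive product is carried on directly.

Step 6
Reactants: 8 2-methoxy-6-methylbenzene-1,4-diol; 9 3,3-dimethylacrylic acid
Product: 12 6-hydroxy-7-methoxy-2,2,5-trimethylchroman-4-one, via mixed sulfonic anhydride 10 (not isolated), via aryl enone 11 (not isolated)
Conditions: P2O5/CH3SO3H (1:10 w/w), Ar, 70 °C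
Reagents that add atoms: none
Why: Friedel–Crafts acylation by the activated acid at the carbon ortho to the unhindered 4-hydroxyl and para to the methoxy group (the reactive position of a resorcinol monoether), then oxa-Michael addition of that hydroxyl to enone 11 closes ring D. The hindered 1-hydroxyl has no free ortho carbon and cannot annulate.

Step 7
Reactants: 12 6-hydroxy-7-methoxy-2,2,5-trimethylchroman-4-one
Product: 14 6,7-dihydroxy-2,2,5-trimethylchroman-4-one, via cyclic bromoborane 13 (not isolated)
Conditions: BBr3 (3 equiv), CH2Cl2, −78 → 0 °C; then H2O
Reagents that add atoms: none
Why: Lewis acid demethylation of a guaiacol unit: the boron bound to the neighbouring 6-oxygen reaches the 7-methoxy group and closes to borate 13, which water cleaves. The ring D ether oxygen is a vinylogous ester oxygen of a boron-complexed ketone and is too weakly basic to be attacked at low temperature.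

Step 8
Reactants: 14 6,7-dihydroxy-2,2,5-trimethylchroman-4-one (1.1 equiv); 5 4-(benzyloxy)-6-chloro-2H-pyran-2-one
Product: 15 7-{[4-(benzyloxy)-2-oxo-2H-pyran-6-yl]oxy}-6-hydroxy-2,2,5-trimethylchroman-4-one
Conditions: KHCO3 (1.0 equiv), degassed DMF, Ar, 20 → 40 °C
Reagents that add atoms: none
Why: Addition–elimination at C6 of the chloropyranone, a vinylogous acid chloride, by the 7-phenoxide. Only the 7-hydroxyl, para to the chromanone carbonyl, is acidic enough for bicarbonate, as in the selective 4-O-alkylation of 3,4-dihydroxyaryl ketones and aldehydes. The weak base leaves the 6-hydroxyl of 15 protonated, which holds back Smiles-type transfer of the pyranonyl group.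

Step 9
Reactants: 15 7-{[4-(benzyloxy)-2-oxo-2H-pyran-6-yl]oxy}-6-hydroxy-2,2,5-trimethylchroman-4-one; 16 but-2-ynoic acid
Product: 18 7-{[4-(benzyloxy)-2-oxo-2H-pyran-6-yl]oxy}-2,2,5-trimethyl-4-oxochroman-6-yl but-2-ynoate, via O-acylisourea 17 (not isolated)
Conditions: DCC (1.2 equiv), DMAP (5 mol%), CH2Cl2, 0 → 20 °C
Reagents that add atoms: none
Why: Steglich esterification, the usual way to aryl but-2-ynoates, acylates the hindered phenol under near-neutral conditions. The small amount of DMAP at low temperature limits addition to the ynoate or the pyranone.

Step 10
Reactants: 18 7-{[4-(benzyloxy)-2-oxo-2H-pyran-6-yl]oxy}-2,2,5-trimethyl-4-oxochroman-6-yl but-2-ynoate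
Product: 20 O-benzyl deformyl mollicellin B (the depsidone with benzyloxy in place of hydroxyl and H in place of formyl on ring A), via bridged bicyclic lactone 19 (not isolated)
Conditions: 1,2-dichlorobenzene (0.005 M), Ar, 180 °C
Reagents that add atoms: none
Why: On heating, the 2-pyranone of 18 acts as a 1,3-dioxygenated diene (C3 to C6) and the ynoate as the electron-poor dienophile in an intramolecular [4+2] cycloaddition, in which the nucleophilic C3 bonds to the methyl-bearing alkyne carbon and the aryloxy-bearing C6 bonds to the alkyne carbon next to the ester carbonyl, giving the 2-oxabicyclo[2.2.2]octadienone 19. Cycloreversion of 19 expels the lactone bridge as CO2 and leaves ring A aromatic with aryloxy, benzyloxy, methyl and carboxyl groups all in place, because the group that leaves is the bridge and not the aryloxide. The closest known reaction type is the tethered 2-pyranone/alkyne Diels–Alder benzannulation with loss of CO2. Ring A closes by cycloaddition followed by cycloreversion; ring C closes in the same event as the seven-membered ring that holds the five-atom tether (catechol O–C=C–O and the ester carbonyl) together with C6 and the adjacent alkyne carbon, a type 1 intramolecular mode with the tether on the diene terminus. No stereocentre is formed in 20, and the two bridgehead centres of racemic 19 vanish on aromatisation. The step needs regioselectivity, which the short tether enforces and the polarity of both partners supports, and chemoselectivity for cycloaddition over transfer of the pyranonyl or butynoyl group, which the neutral, nucleophile-free and highly dilute medium should secure. The ester has to rotate into its less favoured s-cis form to reach the transition state, which is why a high temperature is planned.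

Step 11
Reactants: 20 O-benzyl deformyl mollicellin B
Product: 21 deformyl mollicellin B (ring A phenol)
Conditions: H2 (1 atm), Pd/C, EtOAc, 20 °C
Reagents that add atoms: none
Why: Hydrogenolysis of an aryl benzyl ether; the aryl ester and the electron-rich aryl ketone should not be reduced at 1 atm in a short reaction.

Step 12
Reactants: 21 deformyl mollicellin B
Product: 23 mollicellin B, via α-chloro ether 22 (not isolated)
Conditions: Cl2CHOCH3 (1.5 equiv), TiCl4 (3 equiv), CH2Cl2, −10 → 0 °C; then aq. HCl
Reagents that add atoms: dichloromethyl methyl ether, COC(Cl)Cl
Why: Rieche formylation: TiCl4 binds the ring A phenoxide and delivers the electrophile to an ortho carbon, and the carbon between hydroxyl and ether oxygen is expected to win because the ether oxygen offers titanium a second contact and the site is para to the methyl group, the same preference that turns orsellinates into haematommates. Ring B is deactivated by its TiCl4-bound ketone, and hydrolysis of 22 on work-up frees the aldehyde.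

## Compound list

1 | malonyl dichloride | O=C(Cl)CC(Cl)=O | starting material
2 | 6-chloro-4-hydroxy-2-oxo-2H-pyran-3-carbonyl chloride | O=C(Cl)C1=C(O)C=C(Cl)OC1=O | intermediate
3 | 6-chloro-4-hydroxy-2-oxo-2H-pyran-3-carboxylic acid | OC(=O)C1=C(O)C=C(Cl)OC1=O | intermediate (not isolated)
4 | 6-chloro-4-hydroxy-2H-pyran-2-one | OC1=CC(=O)OC(Cl)=C1 | intermediate
5 | 4-(benzyloxy)-6-chloro-2H-pyran-2-one | ClC1=CC(OCc2ccccc2)=CC(=O)O1 | intermediate
6 | 2-methoxy-6-methylphenol | COc1cccc(C)c1O | starting material
7 | 2-methoxy-6-methyl-1,4-benzoquinone | COC1=CC(=O)C=C(C)C1=O | intermediate
8 | 2-methoxy-6-methylbenzene-1,4-diol | COc1cc(O)cc(C)c1O | intermediate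
9 | 3,3-dimethylacrylic acid (3-methylbut-2-enoic acid) | CC(C)=CC(O)=O | starting material
10 | 3-methylbut-2-enoic methanesulfonic anhydride | CC(C)=CC(=O)OS(C)(=O)=O | intermediate (not isolated)
11 | 1-(3,6-dihydroxy-4-methoxy-2-methylphenyl)-3-methylbut-2-en-1-one | COc1cc(O)c(C(=O)C=C(C)C)c(C)c1O | intermediate (not isolated)
12 | 6-hydroxy-7-methoxy-2,2,5-trimethylchroman-4-one | COc1cc2OC(C)(C)CC(=O)c2c(C)c1O | intermediate
13 | 2-bromo-6,6,9-trimethyl-6,7-dihydro-8H-[1,3,2]dioxaborolo[4,5-g]chromen-8-one (cyclic bromoborane of 14) | BrB1Oc2cc3OC(C)(C)CC(=O)c3c(C)c2O1 | intermediate (not isolated)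
14 | 6,7-dihydroxy-2,2,5-trimethylchroman-4-one | Cc1c(O)c(O)cc2OC(C)(C)CC(=O)c12 | intermediate
15 | 7-{[4-(benzyloxy)-2-oxo-2H-pyran-6-yl]oxy}-6-hydroxy-2,2,5-trimethylchroman-4-one | Cc1c(O)c(OC2=CC(OCc3ccccc3)=CC(=O)O2)cc2OC(C)(C)CC(=O)c12 | intermediate
16 | but-2-ynoic acid | CC#CC(O)=O | starting material
17 | O-(but-2-ynoyl)-N,N′-dicyclohexylisourea | CC#CC(=O)OC(=NC1CCCCC1)NC1CCCCC1 | intermediate (not isolated)
18 | 7-{[4-(benzyloxy)-2-oxo-2H-pyran-6-yl]oxy}-2,2,5-trimethyl-4-oxochroman-6-yl but-2-ynoate | CC#CC(=O)Oc1c(C)c2C(=O)CC(C)(C)Oc2cc1OC1=CC(OCc2ccccc2)=CC(=O)O1 | intermediate (key-step precursor)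
19 | bridged 2-oxabicyclo[2.2.2]octa-5,7-dien-3-one cycloadduct of 18 (racemic; bridgeheads carry the aryloxy group and H) | CC1=C2C(=O)Oc3c(C)c4C(=O)CC(C)(C)Oc4cc3OC25C=C(OCc6ccccc6)C1C(=O)O5 | intermediate (not isolated)
20 | O-benzyl deformyl mollicellin B | Cc1cc(OCc2ccccc2)cc2c1C(=O)Oc1c(C)c3C(=O)CC(C)(C)Oc3cc1O2 | intermediate (key-step product)
21 | deformyl mollicellin B | Cc1cc(O)cc2c1C(=O)Oc1c(C)c3C(=O)CC(C)(C)Oc3cc1O2 | intermediate
22 | chloro(methoxy)methyl derivative of 21 at the ring A carbon between hydroxyl and ether oxygen (racemic) | COC(Cl)c1c(O)cc(C)c2c1Oc1cc3OC(C)(C)CC(=O)c3c(C)c1OC2=O | intermediate (not isolated)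
23 | mollicellin B | Cc1cc(O)c(C=O)c2c1C(=O)Oc1c(cc3c(c1C)C(=O)CC(C)(C)O3)O2 | target

## Step count and least certain steps

Total: 12 steps. Longest linear sequence: 9 steps (steps 4–12, from 6). The pyranone branch (steps 1–3) joins at step 8.

**Step 10 (key step).** The cycloaddition may fail to take place before other thermal processes do. The aryl ester prefers the rotamer that points the alkyne away from the pyranone. The seven-membered transition state has to bring the alkyne over the pyranone face, and this ring size is larger than in the usual tethered cases. Intermolecular cycloaddition, oligomerisation, or thermal transfer of the pyranonyl or butynoyl group could therefore compete.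

Fallback, from 15 to 21: ring A is still made by pyranone–alkyne cycloaddition, but ring C is closed separately. Compound 15 is heated with an excess of benzyl but-2-ynoate F1 (from 16, benzyl bromide and K2CO3) in mesitylene at 160–180 °C. The polarity that guides step 10 should place the ester next to the aryloxy-bearing carbon and give, after loss of CO2, benzyl 4-(benzyloxy)-2-[(6-hydroxy-2,2,5-trimethyl-4-oxochroman-7-yl)oxy]-6-methylbenzoate F2. Hydrogenolysis (H2, Pd/C, EtOAc) removes both benzyl groups to give 4-hydroxy-2-[(6-hydroxy-2,2,5-trimethyl-4-oxochroman-7-yl)oxy]-6-methylbenzoic acid F3. Lactonisation with DCC in toluene, the classical closure of 2-(2-hydroxyaryloxy)benzoic acids to depsidones, returns to the route at 21.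

**Step 8.** Migration of the pyranonyl group to the neighbouring 6-oxygen through a spiro intermediate (Smiles rearrangement), or opening of the pyranone by that oxygen, can set in once the product phenol is ionised. Attack of the phenoxide at the lactone carbonyl, in place of C6, is a second danger.

Fallback, from 14 to 18: the order of the two O-functionalisations is reversed, so that no free hydroxyl ever sits beside the pyranonyl ether. Silylation of 14 (TIPSCl, imidazole, DMF) should take the more acidic and less hindered 7-hydroxyl and give 6-hydroxy-2,2,5-trimethyl-7-[(triisopropylsilyl)oxy]chroman-4-one F4. Steglich esterification with 16 gives 2,2,5-trimethyl-4-oxo-7-[(triisopropylsilyl)oxy]chroman-6-yl but-2-ynoate F5. CsF in DMF at 0 °C in the presence of 5 unmasks the 7-phenoxide, which is arylated in situ and gives 18.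

**Step 12.** Formylation may go to the other ortho carbon, between hydroxyl and methyl, which is para to the ether oxygen. The outcome then depends on how strongly titanium chelation outweighs that electronic preference.

Fallback, from 21 to 23: the competing site is blocked first. Halogenation of orsellinate-type rings prefers the carbon between hydroxyl and methyl, so NBS (1.0 equiv, MeCN, 0 °C) should give the ring A bromophenol F6 (21 with bromine between the methyl and hydroxyl groups). Rieche formylation (Cl2CHOCH3, TiCl4) can then only reach the remaining ortho carbon and gives the bromo aldehyde F7 (23 with bromine at the ring A CH). Brief hydrogenolysis of the C–Br bond (H2, Pd/C, NaOAc, EtOAc) gives 23.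

**Step 6.** Two processes can divert the annulation. The first is ester formation followed by Friedel–Crafts alkylation through the tertiary cation, which leads to a 4,4-dimethyl-dihydrocoumarin skeleton. The second is acylation at the carbon between hydroxyl and methoxy.

Fallback, from 8 to 12: acylation and ring closure are separated. Acetylation of 8 (AcOH, BF3·OEt2, 80 °C) gives 1-(3,6-dihydroxy-4-methoxy-2-methylphenyl)ethan-1-one F8. Kabbe condensation with acetone and pyrrolidine (MeOH, reflux) builds the 2,2-dimethylchromanone ring by enamine aldol condensation and oxa-Michael closure, giving 12 with no cationic alkylation pathway available.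

## Further compounds

F1 | step 10 | benzyl but-2-ynoate | CC#CC(=O)OCc1ccccc1
F2 | step 10 | benzyl 4-(benzyloxy)-2-[(6-hydroxy-2,2,5-trimethyl-4-oxochroman-7-yl)oxy]-6-methylbenzoate | Cc1cc(OCc2ccccc2)cc(Oc2cc3OC(C)(C)CC(=O)c3c(C)c2O)c1C(=O)OCc1ccccc1
F3 | step 10 | 4-hydroxy-2-[(6-hydroxy-2,2,5-trimethyl-4-oxochroman-7-yl)oxy]-6-methylbenzoic acid | Cc1cc(O)cc(Oc2cc3OC(C)(C)CC(=O)c3c(C)c2O)c1C(=O)O
F4 | step 8 | 6-hydroxy-2,2,5-trimethyl-7-[(triisopropylsilyl)oxy]chroman-4-one | Cc1c(O)c(O[Si](C(C)C)(C(C)C)C(C)C)cc2OC(C)(C)CC(=O)c12
F5 | step 8 | 2,2,5-trimethyl-4-oxo-7-[(triisopropylsilyl)oxy]chroman-6-yl but-2-ynoate | CC#CC(=O)Oc1c(C)c2C(=O)CC(C)(C)Oc2cc1O[Si](C(C)C)(C(C)C)C(C)C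
F6 | step 12 | ring A bromophenol (21 with bromine between methyl and hydroxyl) | Cc1c(Br)c(O)cc2c1C(=O)Oc1c(C)c3C(=O)CC(C)(C)Oc3cc1O2
F7 | step 12 | ring A bromo aldehyde (23 with bromine between methyl and hydroxyl) | Cc1c(Br)c(O)c(C=O)c2c1C(=O)Oc1c(C)c3C(=O)CC(C)(C)Oc3cc1O2
F8 | step 6 | 1-(3,6-dihydroxy-4-methoxy-2-methylphenyl)ethan-1-one | COc1cc(O)c(C(C)=O)c(C)c1O
A1 | alternative 1 | methyl 4-(benzyloxy)-2-{[3-hydroxy-4-oxo-3-(prop-1-en-2-yl)cyclobut-1-en-1-yl]oxy}-3,6-dimethylbenzoate (racemic) | COC(=O)c1c(C)cc(OCc2ccccc2)c(C)c1OC1=CC(=O)C1(O)C(C)=C
A2 | alternative 1 | methyl 4-(benzyloxy)-2-(2,5-dihydroxy-3-methylphenoxy)-3,6-dimethylbenzoate | COC(=O)c1c(C)cc(OCc2ccccc2)c(C)c1Oc1cc(O)cc(C)c1O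
A3 | alternative 2 | 7-fluoro-2,2,5-trimethyl-4-oxochroman-6-yl 3,5,7-trioxooctanoate | CC(=O)CC(=O)CC(=O)CC(=O)Oc1c(C)c2C(=O)CC(C)(C)Oc2cc1F
A4 | alternative 2 | 7-fluoro-2,2,5-trimethyl-4-oxochroman-6-yl 2,4-dihydroxy-6-methylbenzoate | Cc1cc(O)cc(O)c1C(=O)Oc1c(C)c2C(=O)CC(C)(C)Oc2cc1F
A5 | alternative 3 | 6-methoxy-1,4,8-trimethyl-9-oxo-9H-xanthen-3-yl acetate | CC(=O)Oc1cc(C)c2C(=O)c3c(C)cc(OC)cc3Oc2c1C
A6 | alternative 3 | depsidone core without ring D (ring A acetate, ring B methyl ether, methyl in place of formyl) | CC(=O)Oc1cc(C)c2C(=O)Oc3c(C)cc(OC)cc3Oc2c1C
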